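Readings and results stem from a simulated flask from invented constants.

3 questions stand on this flask, and we reckon the first of them by one quantity.

- how much target there is at 6.0 d, in percent of the solid substrate charged
- the change that raises the amount of target at 6.0 d, in percent of the solid substrate charged most ("none" if none brings more than 2 percentage points) (dusk / spring / dawn / summer / none)
- amount of target at 6.0 d, in percent of the solid substrate charged, after spring

- dusk: doubling the amount of catalyst, all else as stated
- spring: doubling the dissolution coefficient of the solid substrate, all else as stated
- dawn: doubling the amount of reagent, all else as stated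
- summer: doubling the solubility of the solid substrate, all else as stated

common to all: reagent 0.0525 M

| flask | solid substrate | catalyst | remark | time |
|---|---|---|---|---|
| grey | 0.034 M | 5 mM | run made earlier |  |
| amber | 0.075 M | 5 mM | run made earlier |  |
| flask | 0.050 M | 5.0 mM |  | 6.0 d |

| run | time / d | target / % | solid substrate / % |
|---|---|---|---|
| grey | 0.833 | 3.7 | 88.5 |
| grey | 1.67 | 9.8 | 81.1 |
| grey | 2.50 | 13.3 | 76.1 |
| grey | 3.00 | 17.8 | 72.6 |
| grey | 4.00 | 22.7 | 69.1 |
| grey | 5.00 | 29.2 | 61.7 |
| amber | 0.333 | 0.1 | 98.1 |
| amber | 0.833 | 2.4 | 92.7 |
| amber | 1.67 | 2.4 | 91.0 |
| amber | 2.50 | 7.4 | 90.0 |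
| amber | 4.00 | 12.1 | 85.1 |
| amber | 5.00 | 13.0 | 84.1 |

(standard deviation of a reading: 1 percentage point)

- solid substrate is a solid; its amount is given per volume of the solution
- the numbers in the tables scatter with a standard deviation of 1 percentage point
- at the start none of the solid substrate is in solution

Amber holds about twice the solid substrate of grey, yet by 5.00 d grey has made 1.99 mM d⁻¹ of target and amber 1.95 mM d⁻¹, about the same. Their average, 1.97 mM d⁻¹, is the mean rate: target made per volume per day, from the start to the last reading. At these charges of reagent and catalyst, which the flask shares, formation reads as apparent zero order in the solid substrate.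

We build the flask up from the main step, the mean rate held for 6.0 d:

y = mean rate × time / [solid substrate] charged = 23.6%

Next comes the reagent, which we take as used one for one and as setting the rate in proportion. Its mean concentration is 47.6 mM in the runs up to 5.00 d and 46.6 mM in the flask up to 6.0 d, so it is lower in the flask than in the runs:

y = 23.6% × 0.979 = 23.1%

Last comes the start, with nothing in solution. Amber's first reading, at 0.333 d, shows a lag of 0.295 d, a single reading with its scatter. The mean rate carries that lag over 5.00 d, the flask over 6.0 d:

y = 23.1% × 1.01 = 23.4%

We reckoned no doubling. The forecast gives 23.5%, names summer as best and gives 29.5% after spring, saying “Doubling solubility nearly doubles the rate”.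

The flask gives 23.8%; summer is best, with a gain of 19 percentage points, and spring gives 26.6%.

    starting material + reagent + catalyst → catalyst + target (k = 130 M⁻² h⁻¹)
    solid substrate ⇌ starting material, rate k2*(cs2 - [starting material]) while solid is left; crystals form when [starting material] > cs2 (solubility = 3.60 mM, k = 0.120 h⁻¹)

What the mean rate hides is the starting material, the substrate in solution, which stands at 5.74% of the charge at 3.00 d and 5.89% at 6.00 d. The flask's own target, 11.9 mM over 6.0 d, is a mean rate of 1.98 mM d⁻¹. Carried to the neighbour flask with 0.020 M of solid substrate, our mean rate of 1.97 mM d⁻¹ gives 59.1%, and that flask holds 59.4% of target.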